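A slow flask can be read from its pace. The amber run reached 15 % of target at 1.33 h, and that pace carried on to 2.5 h gives 28.2 %. I call this the straight-line yield: the target a flask holds at a given time if the early pace of the amber run goes on unchanged.

| setting | amber | ochre | flask |
|---|---|---|---|
| starting material | 40 mM | 40 mM | 40 mM |
| reagent in the second phase | 2 equiv | 2 equiv | 2.00 equiv |
| protic impurity | 2 mM | 3 mM | 4.00 mM |
| remark | run made earlier | run made earlier |  |
| time |  |  | 2.5 h |
| volume of the second phase over the first |  |  | 1.0 |

- amber (time / h: target / %): 0.250: 3; 0.833: 10; 1.33: 15; 2.00: 22; 3.00: 22
- ochre (time / h: target / %): 0.667: 8; 1.33: 17; 2.00: 21; 2.50: 21; 3.00: 21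

(standard deviation of a reading: 1.5 percentage points)

- in the second phase: reagent in the second phase; everything else is in the first
- charges count per volume of the first phase; a concentration in a rate is the amount of a species over the volume of its own phase; every rate counts per litre of the first phase
- the earlier runs hold the two phases in the same ratio of volumes as the flask asked about

* amount of target at 2.5 h, in percent of the starting material charged
* the change that raises the amount of target at 2.5 h, in percent of the starting material charged most ("none" if none brings more than 2 percentage points) (south-west / south / none)
* amount of target at 2.5 h, in percent of the starting material charged, after south-west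

- south-west: doubling the transfer coefficient of the reagent in the second phase, all else as stated
- south: doubling the amount of reagent in the second phase, all else as stated

Two extreme versions of the new flask can be solved in the head. In the first, the pace holds, so the new flask stands at the straight-line yield. In the second, target stays on the flat level of the late readings of both earlier runs, whose mean is 21.4 %. These two versions are estimates, not bounds: the flat level comes from runs with 2 mM and 3 mM of protic impurity, while the new flask has 4.00 mM. I expect the new flask nearer the flat version, since the ochre run shows a rise from 2.00 h to 3.00 h smaller than the scatter of 1.5 percentage points. Going from 2 mM to 3 mM of protic impurity lowers the last reading by 1 point, which is also less than the scatter. So I commit to 21.4 %.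

The forecast gives 20 %, lower than mine, and 20.5 % after south-west, and it chooses south: “More reagent should raise the ceiling, so south is best.”

The flask gives 23.3 %, and 25.0 % after south-west, while south adds 10 points against 1.7 points for south-west; the forecast is right on all three.

    starting material + reagent in the reaction phase → target (k = 17.0 M⁻¹ h⁻¹)
    starting material + protic impurity → quenched substrate (k = 17.0 M⁻¹ h⁻¹)
    starting material + target → side product (k = 11.0 M⁻¹ h⁻¹)
    reagent in the reaction phase + target → over-reacted product (k = 5.40 M⁻¹ h⁻¹)
    reagent in the reaction phase ⇌ reagent in the second phase, rate k5*([reagent in the reaction phase] - [reagent in the second phase]/K5) per volume of the first phase (partition coefficient = 2.50, kL = 1.60 h⁻¹)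
    target ⇌ isomer of the product (K = 0.640, k = 0.180 h⁻¹)

The flask holds 82.6 % of its straight-line yield at 2.5 h. In this flask target, an intermediate of consecutive steps, is made 5.03 times faster than it is used at 0.536 h, but 1.25 times faster at 2.50 h. Left until 6.0 h, the same flask holds 22.6 % of target against a straight-line yield of 67.7 %, which is 33.4 % of it.

(The numbers in the tables were computed from invented constants.)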